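Ring C is cut at its acyloin bond C3–C4. The precursor is a salicylaldehyde ether whose O1 side chain is a racemic, fast-enolising β-aryloxy-β-aryl α-keto allyl ester. A chiral triazolylidene can form an acyl anion only at the aromatic aldehyde (C4), which adds to the C3 ketone: one operation closes the pyranone ring (O1, C2, C3, C4, C4a, C8a), places oxygen on C3 and fixes C2 by dynamic kinetic resolution. The step exploits the acyloin C4(=O)–C3(OH) and the acidity of H–C2. The ester, a traceless activating group, later leaves as CO2. Ring A is built from 2,4,6-trihydroxybenzaldehyde by ortho-directed halogenation and two sp3 cross-couplings.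

Key step: step 14

The enantiomer of the triazolium salt that delivers C2 as R is used in step 14.

Step 1
Reactants: 1 (4S)-4-benzyl-1,3-oxazolidin-2-one; 2 3-methylbut-2-enoyl chloride
Product: 3 (4S)-4-benzyl-3-(3-methylbut-2-enoyl)-1,3-oxazolidin-2-one
Conditions: n-BuLi, THF, −78 °C; then 2, −78 to 0 °C
Reagents that add atoms: none
Why: N-acylation of the lithiated Evans oxazolidinone by the acid chloride, with no new stereocentre.

Step 2
Reactants: 3 (4S)-4-benzyl-3-(3-methylbut-2-enoyl)-1,3-oxazolidin-2-one; 4 1-bromo-3-methylbut-2-ene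
Product: 6 (4S)-4-benzyl-3-[(2S)-5-methyl-2-(prop-1-en-2-yl)hex-4-enoyl]-1,3-oxazolidin-2-one, via sodium dienolate 5 (not isolated)
Conditions: NaN(SiMe3)2, THF, −78 °C; then 4, −78 to −20 °C
Reagents that add atoms: none
Why: Evans auxiliary alkylation in its deconjugative form: γ-deprotonation should give the chelated (Z)-dienolate 5, which is prenylated at the α-carbon on the face opposite the benzyl group, so that the (2S) centre is set by the auxiliary.

Step 3
Reactants: 6 (4S)-4-benzyl-3-[(2S)-5-methyl-2-(prop-1-en-2-yl)hex-4-enoyl]-1,3-oxazolidin-2-one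
Product: 7 (2S)-5-methyl-2-(prop-1-en-2-yl)hex-4-en-1-ol
Conditions: LiBH4, H2O (1 equiv), Et2O, 0 °C
Reagents that add atoms: none
Why: Hydride reduction of the exocyclic imide carbonyl should release (S)-lavandulol and the auxiliary without enolising the β,γ-unsaturated α-centre.

Step 4
Reactants: 7 (2S)-5-methyl-2-(prop-1-en-2-yl)hex-4-en-1-ol
Product: 8 (3S)-3-(iodomethyl)-2,6-dimethylhepta-1,5-diene
Conditions: I2, PPh3, imidazole, CH2Cl2, 0 to 23 °C
Reagents that add atoms: iodine, II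
Why: Appel-type iodination by SN2 at the primary carbon, which leaves the neighbouring stereocentre untouched.

Step 5
Reactants: 9 2,4,6-trihydroxybenzaldehyde
Product: 10 2-hydroxy-4,6-bis(triisopropylsilyloxy)benzaldehyde
Conditions: TIPSCl (2.1 equiv), imidazole, DMF, 0 to 23 °C
Reagents that add atoms: chlorotriisopropylsilane, CC(C)[Si](Cl)(C(C)C)C(C)C
Why: Silylation of phenols: the para and one ortho hydroxyl should react, while the second ortho hydroxyl stays free because it is held in the hydrogen bond to the formyl group.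

Step 6
Reactants: 10 2-hydroxy-4,6-bis(triisopropylsilyloxy)benzaldehyde
Product: 11 2-hydroxy-3-iodo-4,6-bis(triisopropylsilyloxy)benzaldehyde
Conditions: NIS (1.0 equiv), CF3CO2H (10 mol %), CH2Cl2, 0 °C
Reagents that add atoms: N-iodosuccinimide, O=C1CCC(=O)N1I
Why: Electrophilic aromatic iodination directed by the free phenol to its ortho position (the future C8), whereas the other open position lies between two bulky silyloxy groups; this ties the free oxygen (future O1) to the carbon that will carry the lavandulyl group.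

Step 7
Reactants: 11 2-hydroxy-3-iodo-4,6-bis(triisopropylsilyloxy)benzaldehyde
Product: 12 3-bromo-6-hydroxy-5-iodo-2,4-bis(triisopropylsilyloxy)benzaldehyde
Conditions: NBS (1.05 equiv), MeCN, 0 °C
Reagents that add atoms: N-bromosuccinimide, O=C1CCC(=O)N1Br
Why: Electrophilic aromatic bromination at the only remaining ring position (the future C6), which is para to the free phenol.

Step 8
Reactants: 8 (3S)-3-(iodomethyl)-2,6-dimethylhepta-1,5-diene; 12 3-bromo-6-hydroxy-5-iodo-2,4-bis(triisopropylsilyloxy)benzaldehyde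
Product: 14 3-bromo-6-hydroxy-5-[(2R)-5-methyl-2-(prop-1-en-2-yl)hex-4-en-1-yl]-2,4-bis(triisopropylsilyloxy)benzaldehyde, via alkylzinc iodide 13 (not isolated)
Conditions: 8, Zn dust, LiCl, THF, 40 °C; then 12, Pd(OAc)2 (3 mol %), SPhos (6 mol %), THF, 25 °C, slow addition of 13
Reagents that add atoms: none
Why: Negishi coupling: zinc insertion into the primary C–I bond does not touch the stereocentre (its descriptor changes from S to R only through the priority rules), and palladium/SPhos should couple at C–I in preference to C–Br while tolerating the free phenol and the aldehyde.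

Step 9
Reactants: 14 3-bromo-6-hydroxy-5-[(2R)-5-methyl-2-(prop-1-en-2-yl)hex-4-en-1-yl]-2,4-bis(triisopropylsilyloxy)benzaldehyde; 15 2-methylbut-3-en-2-ol
Product: 17 2-hydroxy-5-(3-hydroxy-3-methylbutyl)-3-[(2R)-5-methyl-2-(prop-1-en-2-yl)hex-4-en-1-yl]-4,6-bis(triisopropylsilyloxy)benzaldehyde, via alkylborane 16 (not isolated)
Conditions: 15 (excess), 9-BBN, THF, 0 to 23 °C; then 3 M aq. K3PO4, 14, Pd(OAc)2 (5 mol %), SPhos (10 mol %), THF, 50 °C
Reagents that add atoms: none
Why: Anti-Markovnikov hydroboration followed by B-alkyl Suzuki–Miyaura coupling at the remaining C–Br bond; the alkene is used in excess so that no B–H is left to attack the lavandulyl double bonds.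

Step 10
Reactants: 18 2,4-dihydroxybenzaldehyde
Product: 19 2,4-bis(tert-butyldimethylsilyloxy)benzaldehyde
Conditions: TBSCl (2.2 equiv), imidazole, DMF, 23 °C
Reagents that add atoms: tert-butylchlorodimethylsilane, CC(C)(C)[Si](C)(C)Cl
Why: Silylation of both phenols of ring B with imidazole as base.

Step 11
Reactants: 20 dichloroacetyl chloride; 21 prop-2-en-1-ol
Product: 22 prop-2-en-1-yl dichloroacetate
Conditions: pyridine, CH2Cl2, 0 °C
Reagents that add atoms: none
Why: Acylation of the alcohol by the acid chloride.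

Step 12
Reactants: 19 2,4-bis(tert-butyldimethylsilyloxy)benzaldehyde; 22 prop-2-en-1-yl dichloroacetate
Product: 24 prop-2-en-1-yl 3-[2,4-bis(tert-butyldimethylsilyloxy)phenyl]-3-chloro-2-oxopropanoate (racemic), via chloroglycidic ester 23 (not isolated)
Conditions: NaN(SiMe3)2, THF, −78 to 23 °C
Reagents that add atoms: none
Why: Darzens condensation should give the α-chloroglycidic ester 23, which opens at the benzylic carbon with help from the electron-rich ring and rearranges by 1,2-chloride shift to the β-chloro α-keto ester; the racemic centre is intended.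

Step 13
Reactants: 17 2-hydroxy-5-(3-hydroxy-3-methylbutyl)-3-[(2R)-5-methyl-2-(prop-1-en-2-yl)hex-4-en-1-yl]-4,6-bis(triisopropylsilyloxy)benzaldehyde; 24 prop-2-en-1-yl 3-[2,4-bis(tert-butyldimethylsilyloxy)phenyl]-3-chloro-2-oxopropanoate
Product: 25 prop-2-en-1-yl 3-[2,4-bis(tert-butyldimethylsilyloxy)phenyl]-3-{2-formyl-4-(3-hydroxy-3-methylbutyl)-6-[(2R)-5-methyl-2-(prop-1-en-2-yl)hex-4-en-1-yl]-3,5-bis(triisopropylsilyloxy)phenoxy}-2-oxopropanoate (both epimers at the ether carbon)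
Conditions: K2CO3 (1.5 equiv), NaI (10 mol %), acetone, 0 to 23 °C
Reagents that add atoms: none
Why: Williamson-type SN2 alkylation of the only acidic hydroxyl (the phenol next to the formyl group) by the activated benzylic α-keto chloride under iodide catalysis; the new centre C2 forms as both epimers, which step 14 equilibrates.

Step 14
Reactants: 25 prop-2-en-1-yl 3-[2,4-bis(tert-butyldimethylsilyloxy)phenyl]-3-{2-formyl-4-(3-hydroxy-3-methylbutyl)-6-[(2R)-5-methyl-2-(prop-1-en-2-yl)hex-4-en-1-yl]-3,5-bis(triisopropylsilyloxy)phenoxy}-2-oxopropanoate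
Product: 26 prop-2-en-1-yl (2R,3R)-2-[2,4-bis(tert-butyldimethylsilyloxy)phenyl]-3-hydroxy-6-(3-hydroxy-3-methylbutyl)-8-[(2R)-5-methyl-2-(prop-1-en-2-yl)hex-4-en-1-yl]-4-oxo-5,7-bis(triisopropylsilyloxy)-3,4-dihydro-2H-chromene-3-carboxylate
Conditions: cis-2-(pentafluorophenyl)-5a,10b-dihydro-4H,6H-indeno[2,1-b][1,2,4]triazolo[4,3-d][1,4]oxazin-2-ium tetrafluoroborate (15 mol %, the antipode that furnishes 26), K2CO3 (0.5 equiv), tert-butyl methyl ether, 23 °C
Reagents that add atoms: none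
Why: The carbene released from the triazolium salt adds to the aldehyde carbon C4, the only carbonyl of 25 that can give a Breslow intermediate because C3 is a ketone, and the enaminol carbon then attacks the activated C3 ketone; proton transfer and loss of the carbene give the acyloin. The closest known reactions are the carbene-catalysed intramolecular crossed aldehyde–ketone benzoin that gives 3-hydroxychroman-4-ones and the dynamic kinetic crossed benzoin of β-stereogenic α-keto esters. Ring C (O1, C2, C3, C4, C4a, C8a) closes in a 6-exo-trig mode. C3 is set by the catalyst, which selects the face of the ketone, and C2 by dynamic kinetic resolution: H–C2, flanked by ring B, O1 and the 1,2-dicarbonyl, should be exchanged by carbonate faster than either epimer cyclises, and the epimer that places ring B pseudo-equatorial and trans to the new hydroxyl in the chair-like transition state should react. The step needs acyl anion formation at C4 and none at C3; making C3 a ketone excludes the Breslow intermediate whose β-elimination would expel the O1 phenoxide, and aldol addition of the C2 enol to the hindered aldehyde is reversible.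

Step 15
Reactants: 26 prop-2-en-1-yl (2R,3R)-2-[2,4-bis(tert-butyldimethylsilyloxy)phenyl]-3-hydroxy-6-(3-hydroxy-3-methylbutyl)-8-[(2R)-5-methyl-2-(prop-1-en-2-yl)hex-4-en-1-yl]-4-oxo-5,7-bis(triisopropylsilyloxy)-3,4-dihydro-2H-chromene-3-carboxylate
Product: 28 (2R,3R)-2-[2,4-bis(tert-butyldimethylsilyloxy)phenyl]-3-hydroxy-6-(3-hydroxy-3-methylbutyl)-8-[(2R)-5-methyl-2-(prop-1-en-2-yl)hex-4-en-1-yl]-5,7-bis(triisopropylsilyloxy)-2,3-dihydro-4H-chromen-4-one, via β-keto acid 27 (not isolated)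
Conditions: Pd(PPh3)4 (5 mol %), morpholine (5 equiv), THF, 0 to 23 °C, then 12 h at 23 °C
Reagents that add atoms: none
Why: Tsuji–Trost deallylation should give the β-keto acid 27, which loses CO2 to the enediol; ketonisation to the aryl ketone and amine-mediated equilibration through the same enediol should leave the diequatorial 2,3-trans isomer (3R) as the thermodynamic product, while C2, which is not α to the carbonyl, is untouched.

Step 16
Reactants: 28 (2R,3R)-2-[2,4-bis(tert-butyldimethylsilyloxy)phenyl]-3-hydroxy-6-(3-hydroxy-3-methylbutyl)-8-[(2R)-5-methyl-2-(prop-1-en-2-yl)hex-4-en-1-yl]-5,7-bis(triisopropylsilyloxy)-2,3-dihydro-4H-chromen-4-one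
Product: 29 (2R,3R)-2-(2,4-dihydroxyphenyl)-3,5,7-trihydroxy-6-(3-hydroxy-3-methylbutyl)-8-[(2R)-5-methyl-2-(prop-1-en-2-yl)hex-4-en-1-yl]-2,3-dihydro-4H-chromen-4-one
Conditions: Bu4NF (6 equiv), AcOH (6 equiv), THF, 0 °C
Reagents that add atoms: none
Why: Fluoride cleavage of the four aryl silyl ethers, buffered with acetic acid so that neither a phenoxide (C2 epimerisation by ring opening) nor a strong acid (cyclisation of a phenol onto the isopropenyl group or the tertiary alcohol) is present.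

Compound list
1 | (4S)-4-benzyl-1,3-oxazolidin-2-one | O=C1N[C@@H](Cc2ccccc2)CO1 | starting material
2 | 3-methylbut-2-enoyl chloride | CC(C)=CC(=O)Cl | starting material
3 | (4S)-4-benzyl-3-(3-methylbut-2-enoyl)-1,3-oxazolidin-2-one | CC(C)=CC(=O)N1[C@@H](Cc2ccccc2)COC1=O | intermediate
4 | 1-bromo-3-methylbut-2-ene (prenyl bromide) | CC(C)=CCBr | starting material
5 | sodium (1Z)-1-[(4S)-4-benzyl-2-oxo-1,3-oxazolidin-3-yl]-3-methylbuta-1,3-dien-1-olate (dienolate of 3) | [Na+].C=C(C)/C=C(\[O-])N1[C@@H](Cc2ccccc2)COC1=O | intermediate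
6 | (4S)-4-benzyl-3-[(2S)-5-methyl-2-(prop-1-en-2-yl)hex-4-enoyl]-1,3-oxazolidin-2-one | C=C(C)[C@H](CC=C(C)C)C(=O)N1[C@@H](Cc2ccccc2)COC1=O | intermediate
7 | (2S)-5-methyl-2-(prop-1-en-2-yl)hex-4-en-1-ol [(S)-lavandulol] | C=C(C)[C@H](CC=C(C)C)CO | intermediate
8 | (3S)-3-(iodomethyl)-2,6-dimethylhepta-1,5-diene [(S)-lavandulyl iodide] | C=C(C)[C@H](CC=C(C)C)CI | intermediate
9 | 2,4,6-trihydroxybenzaldehyde | O=Cc1c(O)cc(O)cc1O | starting material
10 | 2-hydroxy-4,6-bis(triisopropylsilyloxy)benzaldehyde | O=Cc1c(O)cc(O[Si](C(C)C)(C(C)C)C(C)C)cc1O[Si](C(C)C)(C(C)C)C(C)C | intermediate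
11 | 2-hydroxy-3-iodo-4,6-bis(triisopropylsilyloxy)benzaldehyde | O=Cc1c(O)c(I)c(O[Si](C(C)C)(C(C)C)C(C)C)cc1O[Si](C(C)C)(C(C)C)C(C)C | intermediate
12 | 3-bromo-6-hydroxy-5-iodo-2,4-bis(triisopropylsilyloxy)benzaldehyde | O=Cc1c(O)c(I)c(O[Si](C(C)C)(C(C)C)C(C)C)c(Br)c1O[Si](C(C)C)(C(C)C)C(C)C | intermediate
13 | [(2S)-5-methyl-2-(prop-1-en-2-yl)hex-4-en-1-yl]zinc iodide | C=C(C)[C@H](CC=C(C)C)C[Zn]I | intermediate
14 | 3-bromo-6-hydroxy-5-[(2R)-5-methyl-2-(prop-1-en-2-yl)hex-4-en-1-yl]-2,4-bis(triisopropylsilyloxy)benzaldehyde | C=C(C)[C@H](CC=C(C)C)Cc1c(O)c(C=O)c(O[Si](C(C)C)(C(C)C)C(C)C)c(Br)c1O[Si](C(C)C)(C(C)C)C(C)C | intermediate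
15 | 2-methylbut-3-en-2-ol | C=CC(C)(C)O | starting material
16 | 4-(9-borabicyclo[3.3.1]nonan-9-yl)-2-methylbutan-2-ol | CC(C)(O)CCB1C2CCCC1CCC2 | intermediate
17 | 2-hydroxy-5-(3-hydroxy-3-methylbutyl)-3-[(2R)-5-methyl-2-(prop-1-en-2-yl)hex-4-en-1-yl]-4,6-bis(triisopropylsilyloxy)benzaldehyde | C=C(C)[C@H](CC=C(C)C)Cc1c(O)c(C=O)c(O[Si](C(C)C)(C(C)C)C(C)C)c(CCC(C)(C)O)c1O[Si](C(C)C)(C(C)C)C(C)C | intermediate
18 | 2,4-dihydroxybenzaldehyde | O=Cc1ccc(O)cc1O | starting material
19 | 2,4-bis(tert-butyldimethylsilyloxy)benzaldehyde | O=Cc1ccc(O[Si](C)(C)C(C)(C)C)cc1O[Si](C)(C)C(C)(C)C | intermediate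
20 | dichloroacetyl chloride | O=C(Cl)C(Cl)Cl | starting material
21 | prop-2-en-1-ol (allyl alcohol) | C=CCO | starting material
22 | prop-2-en-1-yl dichloroacetate | C=CCOC(=O)C(Cl)Cl | intermediate
23 | prop-2-en-1-yl 3-[2,4-bis(tert-butyldimethylsilyloxy)phenyl]-2-chlorooxirane-2-carboxylate | C=CCOC(=O)C1(Cl)OC1c1ccc(O[Si](C)(C)C(C)(C)C)cc1O[Si](C)(C)C(C)(C)C | intermediate
24 | prop-2-en-1-yl 3-[2,4-bis(tert-butyldimethylsilyloxy)phenyl]-3-chloro-2-oxopropanoate (racemic) | C=CCOC(=O)C(=O)C(Cl)c1ccc(O[Si](C)(C)C(C)(C)C)cc1O[Si](C)(C)C(C)(C)C | intermediate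
25 | prop-2-en-1-yl 3-[2,4-bis(tert-butyldimethylsilyloxy)phenyl]-3-{2-formyl-4-(3-hydroxy-3-methylbutyl)-6-[(2R)-5-methyl-2-(prop-1-en-2-yl)hex-4-en-1-yl]-3,5-bis(triisopropylsilyloxy)phenoxy}-2-oxopropanoate (both epimers at the ether carbon) | C=C(C)[C@H](CC=C(C)C)Cc1c(OC(C(=O)C(=O)OCC=C)c2ccc(O[Si](C)(C)C(C)(C)C)cc2O[Si](C)(C)C(C)(C)C)c(C=O)c(O[Si](C(C)C)(C(C)C)C(C)C)c(CCC(C)(C)O)c1O[Si](C(C)C)(C(C)C)C(C)C | intermediate
26 | prop-2-en-1-yl (2R,3R)-2-[2,4-bis(tert-butyldimethylsilyloxy)phenyl]-3-hydroxy-6-(3-hydroxy-3-methylbutyl)-8-[(2R)-5-methyl-2-(prop-1-en-2-yl)hex-4-en-1-yl]-4-oxo-5,7-bis(triisopropylsilyloxy)-3,4-dihydro-2H-chromene-3-carboxylate | C=C(C)[C@H](CC=C(C)C)Cc1c(O[Si](C(C)C)(C(C)C)C(C)C)c(CCC(C)(C)O)c(O[Si](C(C)C)(C(C)C)C(C)C)c2c1O[C@H](c1ccc(O[Si](C)(C)C(C)(C)C)cc1O[Si](C)(C)C(C)(C)C)[C@](O)(C(=O)OCC=C)C2=O | intermediate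
27 | (2R,3R)-2-[2,4-bis(tert-butyldimethylsilyloxy)phenyl]-3-hydroxy-6-(3-hydroxy-3-methylbutyl)-8-[(2R)-5-methyl-2-(prop-1-en-2-yl)hex-4-en-1-yl]-4-oxo-5,7-bis(triisopropylsilyloxy)-3,4-dihydro-2H-chromene-3-carboxylic acid | C=C(C)[C@H](CC=C(C)C)Cc1c(O[Si](C(C)C)(C(C)C)C(C)C)c(CCC(C)(C)O)c(O[Si](C(C)C)(C(C)C)C(C)C)c2c1O[C@H](c1ccc(O[Si](C)(C)C(C)(C)C)cc1O[Si](C)(C)C(C)(C)C)[C@](O)(C(=O)O)C2=O | intermediate
28 | (2R,3R)-2-[2,4-bis(tert-butyldimethylsilyloxy)phenyl]-3-hydroxy-6-(3-hydroxy-3-methylbutyl)-8-[(2R)-5-methyl-2-(prop-1-en-2-yl)hex-4-en-1-yl]-5,7-bis(triisopropylsilyloxy)-2,3-dihydro-4H-chromen-4-one | C=C(C)[C@H](CC=C(C)C)Cc1c(O[Si](C(C)C)(C(C)C)C(C)C)c(CCC(C)(C)O)c(O[Si](C(C)C)(C(C)C)C(C)C)c2c1O[C@H](c1ccc(O[Si](C)(C)C(C)(C)C)cc1O[Si](C)(C)C(C)(C)C)[C@@H](O)C2=O | intermediate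
29 | (2R,3R)-2-(2,4-dihydroxyphenyl)-3,5,7-trihydroxy-6-(3-hydroxy-3-methylbutyl)-8-[(2R)-5-methyl-2-(prop-1-en-2-yl)hex-4-en-1-yl]-2,3-dihydro-4H-chromen-4-one (CNP0183552.3) | C=C(C)[C@H](CC=C(C)C)Cc1c(O)c(CCC(C)(C)O)c(O)c2c1O[C@H](c1ccc(O)cc1O)[C@@H](O)C2=O | target

Total step count: 16. Longest linear sequence: 10 steps (steps 1 to 4, 8, 9 and 13 to 16).

Steps most likely to fail

Step 14. The carbene may fail to add to the aldehyde, which is flanked by two oxygen substituents and is electron-rich. The keto ester may also be held back as its enol, or the two C2 epimers may interconvert too slowly for the resolution to be dynamic. Fallback: starting from 25, a reductive ketyl–aldehyde coupling with SmI2 (t-BuOH, THF, −78 °C) should close the same C3–C4 bond and give the chromane-3,4-diol ester F1. Oxidation of its benzylic C4 carbinol with 2-iodoxybenzoic acid (EtOAc, 70 °C) returns to the route at 26. This sequence has no control over C2, so the (2R) series would have to be separated from the (2S) series by chromatography; the two are diastereomers because of the lavandulyl centre. The configuration at C3 does not matter, since step 15 resets it.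

Step 13. The hindered, hydrogen-bonded phenoxide may substitute too slowly, so that dehydrochlorination and self-condensation of 24, or silyl transfer, take over. Fallback: starting from 24, reductive dechlorination (Zn, AcOH) should give the arylpyruvate F2. Diazo transfer (4-acetamidobenzenesulfonyl azide, DBU, MeCN) should then give the α-diazo ketone F3. Insertion of its carbenoid into the O–H bond of phenol 17, catalysed by Rh2(OAc)4 (CH2Cl2, slow addition), returns to the route at 25.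

Step 9. Oxidative addition and transmetalation at a bromide flanked by two silyloxy groups may be slow, and aqueous phosphate at 50 °C may begin to cleave the aryl silyl ethers. Fallback: starting from 14, a base-free Negishi coupling is used. 3-Methylbutane-1,3-diol is iodinated at its primary hydroxyl (I2, PPh3, imidazole) to 4-iodo-2-methylbutan-2-ol F4. This is silylated (Et3SiOTf, 2,6-lutidine) to the triethylsilyl ether F5 and converted with Zn and LiCl into the alkylzinc iodide F6. Coupling with 14 (Pd(OAc)2, CPhos, THF) should give the silyl ether F7, and AcOH–THF–H2O removes the triethylsilyl group to return to the route at 17.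

Further compounds
F1 | step 14 | prop-2-en-1-yl 2-[2,4-bis(tert-butyldimethylsilyloxy)phenyl]-3,4-dihydroxy-6-(3-hydroxy-3-methylbutyl)-8-[(2R)-5-methyl-2-(prop-1-en-2-yl)hex-4-en-1-yl]-5,7-bis(triisopropylsilyloxy)-3,4-dihydro-2H-chromene-3-carboxylate (mixture at C2, C3 and C4) | C=C(C)[C@H](CC=C(C)C)Cc1c(O[Si](C(C)C)(C(C)C)C(C)C)c(CCC(C)(C)O)c(O[Si](C(C)C)(C(C)C)C(C)C)c2c1OC(c1ccc(O[Si](C)(C)C(C)(C)C)cc1O[Si](C)(C)C(C)(C)C)C(O)(C(=O)OCC=C)C2O
F2 | step 13 | prop-2-en-1-yl 3-[2,4-bis(tert-butyldimethylsilyloxy)phenyl]-2-oxopropanoate | C=CCOC(=O)C(=O)Cc1ccc(O[Si](C)(C)C(C)(C)C)cc1O[Si](C)(C)C(C)(C)C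
F3 | step 13 | prop-2-en-1-yl 3-[2,4-bis(tert-butyldimethylsilyloxy)phenyl]-3-diazo-2-oxopropanoate | C=CCOC(=O)C(=O)C(=[N+]=[N-])c1ccc(O[Si](C)(C)C(C)(C)C)cc1O[Si](C)(C)C(C)(C)C
F4 | step 9 | 4-iodo-2-methylbutan-2-ol | CC(C)(O)CCI
F5 | step 9 | triethyl[(4-iodo-2-methylbutan-2-yl)oxy]silane | CC[Si](CC)(CC)OC(C)(C)CCI
F6 | step 9 | [3-methyl-3-(triethylsilyloxy)butyl]zinc iodide | CC[Si](CC)(CC)OC(C)(C)CC[Zn]I
F7 | step 9 | 2-hydroxy-3-[(2R)-5-methyl-2-(prop-1-en-2-yl)hex-4-en-1-yl]-5-[3-methyl-3-(triethylsilyloxy)butyl]-4,6-bis(triisopropylsilyloxy)benzaldehyde | C=C(C)[C@H](CC=C(C)C)Cc1c(O)c(C=O)c(O[Si](C(C)C)(C(C)C)C(C)C)c(CCC(C)(C)O[Si](CC)(CC)CC)c1O[Si](C(C)C)(C(C)C)C(C)C
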